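Late in the runs the solid was still going at a steady pace. Over 50.0 s the north-west run lost it at 1.81 × 10⁻⁴ M s⁻¹ and the south run at 1.87 × 10⁻⁴ M s⁻¹, from different charges. So I read this feed as zero order in solid, and more solid promised no more feed. At that pace the south charge lasts 315 s, longer than 2.0 min. I decided to leave both charges and run the south flask on.

| flask | solid substrate | partner | remark | time |
|---|---|---|---|---|
| south | 0.057 M | 0.057 M | the very flask that is asked about, followed so far |  |
| north-west | 0.038 M | 0.057 M | run made earlier |  |
| flask | 0.057 M | 0.0570 M |  | 2.0 min |

| run | time / s | starting material / % | solid substrate / % |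
|---|---|---|---|
| south | 10.0 | 1.7 | 96.7 |
| south | 15.0 | 2.5 | 95.5 |
| south | 25.0 | 3.2 | 91.9 |
| south | 50.0 | 2.6 | 83.6 |
| north-west | 10.0 | 2.7 | 95.4 |
| north-west | 12.0 | 3.2 | 94.3 |
| north-west | 20.0 | 3.3 | 90.5 |
| north-west | 30.0 | 4.2 | 85.9 |
| north-west | 50.0 | 4.1 | 76.2 |

(standard deviation of a reading: 0.3 percentage points)

- solid, in amounts per volume of the solution: solid substrate
- the earlier runs were read with a standard deviation of 0.3 percentage points
- at the start none of the solid substrate is in solution
- starting material means what is dissolved; the solid is not counted in it

- concentration of starting material at 2.0 min, in M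
- concentration of solid substrate at 2.0 min, in M
- concentration of target at 2.0 min, in M
- concentration of partner at 2.0 min, in M

In the north-west run, [starting material] read 4.2% and then 4.1%. I took that as a quasi-steady state, with feed balanced by reaction with partner. At the last reading [starting material] read 0.00156 M, and from the solid lost I reckoned [partner] at 0.0495 M. Feed over their product gave a reading of 2.34 M⁻¹ s⁻¹, which I call the drain constant: the second-order constant for loss of dissolved starting material. For the south flask at 2.0 min I reckoned [partner] 0.0369 M, so [starting material] 0.00209 M.

The forecast gave [starting material] 0.0022 M, above mine, solid 0.0348 M, target 0.02 M and partner 0.037 M. Its words were “dissolution looks zero order in solid”.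

The flask gave [starting material] 0.00206 M, solid 0.0353 M, partner 0.0374 M and target 0.00673 M, below the forecast. Of the solid charged, it held target 11.8% and isomer of the product 21.4%.

    starting material + partner → intermediate + by-product (k = 2.20 M⁻¹ s⁻¹)
    intermediate ⇌ target (K = 11.0, k = 0.340 s⁻¹)
    intermediate ⇌ isomer of the product (K = 230, k = 0.210 s⁻¹)
    solid substrate ⇌ starting material, rate k4*(cs4 - [starting material]) while solid is left; crystals form when [starting material] > cs4 (solubility = 26.0 mM, k = 0.00740 s⁻¹)

With the flask's own [partner], the drain constant gives [starting material] 0.00206 M. The neighbouring flask was charged with 0.23 M of partner, and it ended with [partner] 0.208 M. The same reckoning gives it 3.71 × 10⁻⁴ M, and it held 4.14 × 10⁻⁴ M. Its solid stood at 0.0343 M, and its target at 0.00754 M.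

The readings come from a simulation for substances that don't exist, and the scatter is random.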